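**Late readings.** At 39 min the blue and amber runs stand close, at 0.563 M and 0.609 M of target, although amber was charged 1.50 times the substrate of blue.

| setting | blue | teal | amber | grey |
|---|---|---|---|---|
| substrate | 0.800 M | 0.800 M | 1.20 M | 2.40 M |
| partner | 0.640 M | 1.90 M | 0.640 M | 0.210 M |
| time |  |  |  | 39 min |

- blue run (time / min: [target] / M): 1.6: 0.020; 3.5: 0.082; 7.8: 0.179; 17: 0.387; 39: 0.563
- teal run (time / min: [target] / M): 1.6: 0; 3.5: 0.046; 7.8: 0.097; 17: 0.282; 39: 0.573
- amber run (time / min: [target] / M): 1.6: 0.016; 3.5: 0.092; 7.8: 0.264; 17: 0.506; 39: 0.609

(each reading ± 0.01 M)

- Overall: substrate + partner -> target.
- Constant volume, constant temperature.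
- Bound and free are read together.
- An order is taken over about fifteen percent of the charge, up and down.

1. apparent order in [partner] of the starting rate, round the charge of the blue run (the rate where two percent of its substrate have turned into target)
2. apparent order in [substrate] of the starting rate, round the charge of the blue run (the rate where two percent of its substrate have turned into target) (one fixed amount of target, the same in the runs compared)
3. target in the grey run at 39 min, as a share of the substrate charged

**Partner balance.** Each target takes one partner, so the partner left, free and bound counted together, is at most the charge minus the target. Blue and amber were both charged 0.640 M of partner, less than their substrate. Partner is therefore the limiting reagent in both, and target cannot pass that charge. Blue stands at 88.0% of it and amber at 95.2%. We call κ the first-order constant of that partner left, read between 17 min and 39 min. It reads 0.0541 min⁻¹ in blue and 0.0665 min⁻¹ in amber, so amber closes on the same charge faster. Both are readings, and each carries a scatter of 0.01 M on the amount left.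

**Grey reckoning.** The grey run's charges give 8.75%: this is its ceiling share c, partner charged over substrate charged. At amber's κ, 7.46% of grey's partner charge remains at 39 min, so our reckoning gives 8.10% of the substrate. Grey holds twice amber's substrate, and κ read higher in amber than in blue, so we take this as the low end and expect a value between it and c.

**The forecast.** It gives −0.35 and 1.25 for the orders and 8.4% for the grey run, higher than our low end, saying “Grey should therefore be nearly complete by 39 min”.

**The flask.**

    substrate ⇌ intermediate (0.1236 min⁻¹, 0.1200 min⁻¹)
    intermediate + partner → target (2.736 L mol⁻¹ min⁻¹)
    2 partner → lost reagent (0.09900 L mol⁻¹ min⁻¹)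
    substrate + partner ⇌ idle substrate-reagent adduct, settled at all times (6.860 L mol⁻¹)

The orders come out at 0.064 in partner and 0.64 in substrate, against the forecast's −0.35 and 1.25. The grey run gives 8.74%, which is 99.9% of c, so nearly all of its ceiling is reached. The path from partner to lost reagent makes no difference to this share. The amber run has a ceiling share of 53.3%, and its target came to 0.600 M at 26.7 min, which is 93.8% of that ceiling.

The readings stem from a simulated flask with made-up constants; noise was put on by code.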